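Start from Monday's run, which held 27% target at 6.00 d, and ask what its reagent bought. These are the flasks, the readings and the questions.

all flasks: starting material 0.10 M

| charge | reagent in the second phase | protic impurity | remark | time | volume of the second phase over the first |
|---|---|---|---|---|---|
| Monday's | 0.070 M | 2.5 mM | run made earlier |  |  |
| Wednesday's | 0.070 M | 10 mM | run made earlier |  |  |
| Thursday's | 0.11 M | 5 mM | run made earlier |  |  |
| flask | 0.0700 M | 5.00 mM |  | 10 d | 2.0 |

| run | time / d | target / % |
|---|---|---|
| Monday's | 0.500 | 6 |
| Monday's | 1.67 | 13 |
| Monday's | 3.00 | 17 |
| Monday's | 4.00 | 22 |
| Monday's | 6.00 | 27 |
| Wednesday's | 1.25 | 10 |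
| Wednesday's | 2.50 | 15 |
| Wednesday's | 4.00 | 21 |
| Wednesday's | 5.00 | 21 |
| Wednesday's | 6.00 | 23 |
| Thursday's | 0.500 | 9 |
| Thursday's | 0.833 | 11 |
| Thursday's | 1.67 | 17 |
| Thursday's | 3.00 | 25 |
| Thursday's | 6.00 | 32 |

(each reading ± 1.5 percentage points)

* how much target there is at 10 d, in percent of the starting material charged
* the change that raises the amount of target at 10 d, in percent of the starting material charged most ("none" if none brings more than 2 percentage points) (east / south-west / none)
* amount of target at 10 d, in percent of the starting material charged, after east

- east: doubling the amount of reagent in the second phase, all else as stated
- south-west: doubling the transfer coefficient of the reagent in the second phase, all else as stated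

- in the second phase: reagent in the second phase; everything else is in the first
- charges count per volume of the first phase; a concentration in a rate is the amount of a species over the volume of its own phase; every rate counts per litre of the first phase
- steps that have been proposed: reagent in the reaction phase <-> reagent in the second phase; starting material + reagent in the reaction phase -> target; 2 reagent in the reaction phase -> homo dimer; starting material + protic impurity -> quenched substrate; reagent in the reaction phase + target -> over-reaction product
- the earlier runs hold the two phases in the same ratio of volumes as the flask asked about

Read the row at 6.00 d of each run and form the return on reagent (the reagent yield): target made over reagent in the second phase charged, both in M, which for Monday's run reads 0.386.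

Now compare the rows. Wednesday's run has the same charge of reagent, but [protic impurity] is 10 mM against 2.5 mM, and it returns 0.329, less than Monday's run.

The asked flask's 5.00 mM stands as many times above the lower value as below the higher, so take the mean of the two returns, 0.357. My own reckoning for the asked flask is thus 25.0% target at 6.00 d. Monday's run is still climbing, from 22% at 4.00 d, so expect more than that at 10 d.

Thursday's run shares the asked flask's impurity but has 0.11 M reagent. It holds more target than my 25.0%, yet returns 0.291, less than 0.357. So expect doubling the reagent to add target at a falling return. No run varies the transfer, so choose east on Thursday's evidence.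

The forecast gives 31% (28% to 35%), chooses east, and gives 40% (35% to 46%) after east, holding that “The ceiling scales roughly as reagent” to the power 0.45.

The asked flask holds 27.8% target at 10 d, a return of 0.398, with 10.5% over-reaction product beside it.

    reagent in the reaction phase ⇌ reagent in the second phase, rate k1*([reagent in the reaction phase] - [reagent in the second phase]/K1) per volume of the first phase (partition coefficient = 1.10, kL = 5.50 × 10⁻⁵ s⁻¹)
    starting material + reagent in the reaction phase → target (k = 7.10 × 10⁻⁵ M⁻¹ s⁻¹)
    2 reagent in the reaction phase → homo dimer (k = 7.10 × 10⁻⁵ M⁻¹ s⁻¹)
    starting material + protic impurity → quenched substrate (k = 0.00280 M⁻¹ s⁻¹)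
    reagent in the reaction phase + target → over-reaction product (k = 8.50 × 10⁻⁵ M⁻¹ s⁻¹)

The better change is east, gaining 4 percentage points against 0.078 points for south-west, but the flask after east reaches 31.8% at 10 d, which is 8.2 points under the forecast. The doubled charge of that flask returns 0.227 at 10 d, below the 0.398 of the asked flask at the same time and below the 0.291 read from Thursday's run at 6.00 d.

The earlier runs and the new flask were computed for substances that don't exist.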